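In the dawn run and in Monday's, a small charge of L enters a large charge of D, and it keeps coming that way, a trickle over 2.5 d.

| flask | L | D | remark | time |
|---|---|---|---|---|
| noon | 0.59 M (fed, over 2.5 d) | 0.37 equiv | run made earlier; the fed solution adds 0.20 times the starting volume |  |
| dawn | 0.59 M (fed, over 2.5 d) | 3.4 equiv | run made earlier; the fed solution adds 0.20 times the starting volume |  |
| Monday's | 0.59 M (fed, over 2.5 d) | 4.00 equiv | the fed solution adds 0.20 times the starting volume | 2.5 d |
| Sunday's | 0.59 M (fed, over 2.5 d) | 0.500 equiv | the fed solution adds 0.20 times the starting volume | 2.5 d |

- noon (time / h: Q / %, L / %): 4.00: 1.2, 5.3; 10.0: 2.8, 11.4; 20.0: 7.4, 16.8; 30.0: 12.2, 21.4; 40.0: 15.8, 27.2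
- dawn (time / h: Q / %, L / %): 8.00: 4.3, 3.7; 15.0: 7.0, 3.8; 25.0: 7.6, 3.3; 30.0: 9.0, 4.6; 40.0: 9.9, 4.4

(scatter of a reading: 0.5 percentage points)

- charges are per starting volume, the dose included; the dosed solution carries all of it
- what may be going on: L <-> X; D + Q -> J; D + J <-> Z; L + D -> Q
- percentages count the whole charge, also what has not yet gone in

- which of these holds the largest part of the L at the end of Monday's (Z / J / Q / L)
- which of these holds the largest part of the L at the end of Sunday's (Z / J / Q / L)
- how much Q is there at the end of Monday's, in percent of the L charged

In the dawn run, each portion of L meets excess D: L reads 3.7% at 8.00 h and 4.4% at 40.0 h, a level rather than a pile, though some L can slip to X. Q reads 4.3% at that first reading and climbs towards its own level, where what L hands to Q matches what Q hands on to J. Both hand-overs run with the same D, so D cancels from the balance. That leaves the level ratio, Q over L at that balance, 2.25 at the last dawn reading, where Q is still rising; we take it as a reading of the selectivity factor of the first addition over the second. Two equal, independent sites on L would give 2, and with 0.5 percentage points of scatter on an L of 4.4% we can't tell our reading from that zero of the scale.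

Noon, with 0.37 equiv of D, shows no level: L climbs to 27.2% by 40.0 h, where Q over L is 0.581. Sunday's charges 0.500 equiv of D, the limiting reagent there, and we expect it to look like noon, whose last reading has L above Q.

We read the end of Monday's as the dawn flask continued. Monday's starts with 0.600 equiv more D, but it is read 20.0 h later, and that extra feed, 33.3% of the L, takes about 0.667 equiv of D at two D to each L. The D left at the end of Monday's should then be about what the dawn flask held at its last reading, and L enters both at the same rate, so we expect Q near 9.9%.

The forecast says J for Monday's, L for Sunday's, and 10.5% of Q, a little above ours; of Monday's it writes “Most material passes through to J”.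

    L ⇌ X (K = 3.00, k = 0.0350 /h)
    D + Q → J (k = 0.120 /M/h)
    D + J ⇌ Z (K = 0.260 /M, k = 0.280 /M/h)
    L + D → Q (k = 0.250 /M/h)

Of the four asked about, Monday's ended with J largest at 61.3% and Q at 10.4%, and Sunday's with L largest at 34.5%. At 1.27 d in Monday's, L was used by the step with D 12 times as fast as by the forward step to X alone, and by the end those steps had a net turnover of 88.6% and 5.91% of the L charged. Monday's Q stood at 1.89 times its L of 5.51%, against the 2.25 read at dawn. The same flask read at 6.0 d holds L 0.13%; 2.25 times that is 0.288%, and its Q is 0.293%.

The readings stem from a simulated flask for substances that don't exist; scatter was added.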